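(Readings and results are calculated with constants of no real substance; the scatter is artificial.)

Start from amounts. In the flask asked about, followed so far as the north-east run, add substrate and target, and call what they fall short of the charge the missing share.

| flask | substrate | reagent in the second phase | remark | time | volume of the second phase over the first |
|---|---|---|---|---|---|
| north-east | 1 M | 2 M | the very flask that is asked about, followed so far |  |  |
| flask | 1.0 M | 2.00 M |  | 3.0 h | 1.0 |

- north-east (time / min: target / %, substrate / %): 2.00: 12.8, 88.0; 6.00: 37.0, 53.3; 10.0: 49.4, 31.9; 15.0: 52.4, 14.8; 20.0: 48.6, 6.8; 30.0: 40.7, 0; 40.0: 35.7, 1.3

(scatter of a reading: 1 percentage point)

- in the second phase: reagent in the second phase; everything else is in the first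
- charges count per volume of the first phase; a concentration in a rate is the amount of a species over the volume of its own phase; every rate counts per litre of the first phase
- the earlier runs hold the two phases in the same ratio of volumes as the flask asked about

* amount of target at 3.0 h, in percent of the substrate charged
* the change that raises the amount of target at 3.0 h, in percent of the substrate charged most ("none" if none brings more than 2 percentage points) (Monday's / Friday's / none)
* amount of target at 3.0 h, in percent of the substrate charged, after Friday's

- Monday's: doubling the amount of reagent in the second phase, all else as stated
- Friday's: doubling the transfer coefficient of the reagent in the second phase, all else as stated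

Read the table row against row. My reckoning goes as follows. In the north-east run, at 10.0 min the missing share is 18.7% and at 15.0 min it is 32.8%. Per unit of target present, that is a growth of 0.0554 /min, with the ratio R of missing share to target near 0.506.

Between 30.0 min and 40.0 min it goes from 59.3% to 63.0%. So the growth per unit of target has sunk to 0.00969 /min, with R near 1.60.

Growth that falls as R rises looks like a way back, so I treat target and the missing share as a reversible pair. A straight line through those two points reaches zero growth at R = 1.83. This is a reading, resting on a late difference of readings with scatter 1 percentage point.

The end share of target, the part of the turned-over substrate that stays target once R stops moving, is then 1/(1+R) = 35.3%. If the pair behaves so, that is thermodynamic rather than kinetic control.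

The same line gives a relaxation half-life of 5.86 min, far shorter than 3.0 h. In the north-east run, substrate already reads 0% at 30.0 min. So I expect the end share in the flask asked about at the asked time, and no gain from either change.

The forecast says 10%, none, and 9% after Friday's, holding that “target decays second-order”. On the amount of target it differs from my reckoning.

The flask gives 34.5%, best change none, and 34.5% after Friday's.

    reagent in the reaction phase ⇌ reagent in the second phase, rate k1*([reagent in the reaction phase] - [reagent in the second phase]/K1) per volume of the first phase (partition coefficient = 2.05, kL = 0.00214 /s)
    substrate + reagent in the reaction phase → target (k = 0.0173 /M/s)
    target ⇌ isomer of the product (K = 1.90, k = 0.00129 /s)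
    reagent in the reaction phase ⇌ dormant form (K = 1.10, k = 3.26 × 10⁻⁴ /s)

In this flask, target stands at 34.5% at 1.50 h and at 34.5% at 30.0 h. The end share times the turned-over part of this flask gives 35.3%.

In the neighbour flask with [substrate] charged at 2.5 M, 20% of the substrate is still there at 3.00 h, so the end share times the turned-over part gives 28.2%. The neighbour flask gives 27.6%.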